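The target is 2-hydroxy-3-icosyl-5-methoxy-1,4-benzoquinone. Its one six-membered carbocycle is numbered C1 (C=O), C2 (OH), C3 (icosyl), C4 (C=O), C5 (OMe), C6 (H).
Feature used: C3 lies between the oxygen-bearing C2 and C4, so a 2-alkylresorcinol is hidden in the quinone. The only two nucleophilic carbons of that resorcinol are C1 and C5, the two ring atoms that still need oxygen.
Disconnections, backwards: C5–OMe by hydroxyl/methoxy exchange on the 2,5-dihydroxyquinone; the quinone from 3-icosylbenzene-1,2,4,5-tetrol by air; C1–O and C5–O together by a double Dakin oxidation of 4,6-dihydroxy-5-icosylbenzene-1,3-dicarbaldehyde; both formyl carbons by a double Duff reaction on 2-icosylresorcinol; the chain bond C1'=C2' by a Wittig reaction.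
Ring order: no ring is formed. The single ring is bought as the arene of 2,6-dimethoxybenzaldehyde, whose formyl carbon becomes C1' of the chain, and it is raised to the quinone level only at the end.
Key step: step 6

Remark on the chemistry: the target has no stereocentre, and the alkene geometry created by the Wittig reaction is erased by hydrogenation. The 2,5-dihydroxyquinone is drawn as one of two degenerate tautomers, so the outer oxygens (on C1 and C5) are equivalent to each other, as are the inner oxygens (on C2 and C4).

Step 1
Reactants: 1 1-bromononadecane; 2 triphenylphosphine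
Product: 3 nonadecyl(triphenyl)phosphonium bromide
Conditions: PPh3 (1.05 equiv), MeCN, reflux, 48 h; trituration with Et2O
Reagents that add atoms: triphenylphosphine (2), c1ccc(cc1)P(c1ccccc1)c1ccccc1
Why: SN2 quaternisation of an unhindered primary bromide by triphenylphosphine (phosphonium salt formation) has no competing pathway, and the salt is freed from excess reagents by trituration.

Step 2
Reactants: 3 nonadecyl(triphenyl)phosphonium bromide; 4 2,6-dimethoxybenzaldehyde
Product: 6 2-[(Z)-icos-1-en-1-yl]-1,3-dimethoxybenzene, via nonadecylidenetriphenylphosphorane 5 (not isolated)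
Conditions: KOtBu (1.1 equiv), THF, 0 °C, 1 h; then 4, 0 °C to rt
Reagents that add atoms: none
Why: Wittig olefination, in which the non-stabilised ylide 5 adds even to the doubly ortho-substituted but non-enolisable aldehyde 4 and forms the C1'=C2' bond next to the ring, expected mainly as the Z alkene with some E isomer carried along, which does not matter because step 3 removes the geometry.

Step 3
Reactants: 6 2-[(Z)-icos-1-en-1-yl]-1,3-dimethoxybenzene
Product: 7 2-icosyl-1,3-dimethoxybenzene
Conditions: H2 (1 atm), 10% Pd/C, EtOAc, rt
Reagents that add atoms: none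
Why: Heterogeneous catalytic hydrogenation saturates the styrene-type double bond of both geometric isomers to the same alkane, while the arene and its methyl ethers are inert at 1 atm and room temperature.

Step 4
Reactants: 7 2-icosyl-1,3-dimethoxybenzene
Product: 9 2-icosylbenzene-1,3-diol, via bis(dibromoboryl) ether 8 (not isolated)
Conditions: BBr3 (2.5 equiv), CH2Cl2, −78 °C to rt; then H2O, 0 °C
Reagents that add atoms: none
Why: Lewis-acid cleavage of aryl methyl ethers, in which BBr3 binds each ether oxygen, bromide attacks the methyl carbon in an SN2 step and the aryl borate 8 is hydrolysed on quenching, with nothing else in the saturated substrate able to react.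

Step 5
Reactants: 9 2-icosylbenzene-1,3-diol; 10 hexamethylenetetramine
Product: 12 4,6-dihydroxy-5-icosylbenzene-1,3-dicarbaldehyde, via bis(aldimine) 11 (not isolated)
Conditions: 10 (4 equiv), CF3CO2H, reflux, Ar, 24 h; then 4 M aq HCl, 90 °C, 1 h
Reagents that add atoms: hexamethylenetetramine (10), C1N2CN3CN1CN(C2)C3; water, O
Why: Duff formylation in CF3CO2H, known in its twofold form for simple 2-alkylresorcinols and 4-substituted phenols: iminium ions from protonated 10 attack the only two activated positions (C1 and C5 of the target numbering, each ortho to one hydroxyl and para to the other), a hydride shift raises each benzylic amine to the aldimine level, aqueous acid hydrolyses 11, and C6, meta to both hydroxyls, stays untouched.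

Step 6
Reactants: 12 4,6-dihydroxy-5-icosylbenzene-1,3-dicarbaldehyde
Product: 16 3-icosylbenzene-1,2,4,5-tetrol, via formyl aryl formate 13 (not isolated), via trihydroxybenzaldehyde 14 (not isolated), via trihydroxyaryl formate 15 (not isolated)
Conditions: 30% aq H2O2 (2.1 equiv, added over 1 h), NaOH (5 equiv), degassed THF/H2O, Ar, 0 °C to rt; then degassed 2 M aq HCl; crude product carried on at once
Reagents that add atoms: hydrogen peroxide, OO
Why: This is a Dakin oxidation, the closest known reaction type being the conversion of ortho- and para-hydroxybenzaldehydes into catechols and hydroquinones by alkaline H2O2, here used at both formyl groups of one ring. HOO− attacks a formyl carbon of the bis-phenoxide of 12, and in the perhydrate the ring carbon (C1 first, C5 second, the two being equivalent through the mirror plane that runs through C3 and C6) shifts from carbon to the nearer peroxide oxygen while hydroxide departs, which makes the C1–O and C5–O bonds. Formates 13 and 15 are saponified by the base as soon as they form, so the sequence should run 12, 13, 14, 15, 16 in one flask. No ring is closed and no stereocentre is created. The first selectivity needed is aryl over hydride migration (the latter would end in a carboxylic acid), and it is secured because each migrating carbon stands ortho to one phenoxide and para to the other, which raises its migratory aptitude. The second is attack on the aldehyde in preference to oxidation of the electron-rich 14 and 16, and it is secured by exclusion of air, low temperature and slow dosing of barely more than two equivalents of peroxide, any 16 that is nevertheless oxidised merely arriving early at the product of step 7.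

Step 7
Reactants: 16 3-icosylbenzene-1,2,4,5-tetrol
Product: 17 2,5-dihydroxy-3-icosylcyclohexa-2,5-diene-1,4-dione
Conditions: air sparge, THF/MeOH (1:1), rt
Reagents that add atoms: none
Why: Autoxidation of a hydroquinone, in which the tetrol, the most electron-rich compound of the route, gives up two electrons and two protons to O2 and should stop at 17, whose two vinylogous acid units make further oxidation by air unfavourable.

Step 8
Reactants: 17 2,5-dihydroxy-3-icosylcyclohexa-2,5-diene-1,4-dione
Product: 18 Irisoquin D (2-hydroxy-3-icosyl-5-methoxycyclohexa-2,5-diene-1,4-dione)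
Conditions: MeOH/CH2Cl2 (3:1), conc. H2SO4 (cat.), 40 °C, followed by TLC and stopped at the mono-ether
Reagents that add atoms: methanol, CO
Why: Acid-catalysed vinylogous Fischer esterification (addition–elimination), in which methanol adds to the protonated quinone at C5, whose neighbour C6 bears only hydrogen, and water leaves, whereas the same attack at C2 is hindered by the icosyl chain on C3, so the exchange should stop at the outer mono-ether.

Compound list
1 | 1-bromononadecane | CCCCCCCCCCCCCCCCCCCBr | starting material
2 | triphenylphosphine | c1ccc(cc1)P(c1ccccc1)c1ccccc1 | starting material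
3 | nonadecyl(triphenyl)phosphonium bromide | CCCCCCCCCCCCCCCCCCC[P+](c1ccccc1)(c1ccccc1)c1ccccc1.[Br-] | intermediate
4 | 2,6-dimethoxybenzaldehyde | COc1cccc(OC)c1C=O | starting material
5 | nonadecylidene(triphenyl)phosphorane (ylide, not isolated) | CCCCCCCCCCCCCCCCCCC=P(c1ccccc1)(c1ccccc1)c1ccccc1 | intermediate
6 | 2-[(Z)-icos-1-en-1-yl]-1,3-dimethoxybenzene (minor E isomer carried along) | CCCCCCCCCCCCCCCCCC/C=C\c1c(OC)cccc1OC | intermediate
7 | 2-icosyl-1,3-dimethoxybenzene | CCCCCCCCCCCCCCCCCCCCc1c(OC)cccc1OC | intermediate
8 | 2-icosyl-1,3-phenylene bis(dibromoborinate), the bis(dibromoboryl) ether (not isolated) | CCCCCCCCCCCCCCCCCCCCc1c(OB(Br)Br)cccc1OB(Br)Br | intermediate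
9 | 2-icosylbenzene-1,3-diol (2-icosylresorcinol) | CCCCCCCCCCCCCCCCCCCCc1c(O)cccc1O | intermediate
10 | hexamethylenetetramine | C1N2CN3CN1CN(C2)C3 | starting material
11 | 2-icosyl-4,6-bis(iminomethyl)benzene-1,3-diol (bis-aldimine, present as its iminium trifluoroacetate, nitrogen residues from 10 omitted, not isolated) | CCCCCCCCCCCCCCCCCCCCc1c(O)c(C=N)cc(C=N)c1O | intermediate
12 | 4,6-dihydroxy-5-icosylbenzene-1,3-dicarbaldehyde | CCCCCCCCCCCCCCCCCCCCc1c(O)c(C=O)cc(C=O)c1O | intermediate
13 | 5-formyl-2,4-dihydroxy-3-icosylphenyl formate (not isolated) | CCCCCCCCCCCCCCCCCCCCc1c(O)c(OC=O)cc(C=O)c1O | intermediate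
14 | 2,4,5-trihydroxy-3-icosylbenzaldehyde (not isolated) | CCCCCCCCCCCCCCCCCCCCc1c(O)c(O)cc(C=O)c1O | intermediate
15 | 2,4,5-trihydroxy-3-icosylphenyl formate (not isolated) | CCCCCCCCCCCCCCCCCCCCc1c(O)c(O)cc(OC=O)c1O | intermediate
16 | 3-icosylbenzene-1,2,4,5-tetrol | CCCCCCCCCCCCCCCCCCCCc1c(O)c(O)cc(O)c1O | intermediate
17 | 2,5-dihydroxy-3-icosylcyclohexa-2,5-diene-1,4-dione | CCCCCCCCCCCCCCCCCCCCC1=C(O)C(=O)C=C(O)C1=O | intermediate
18 | Irisoquin D, 2-hydroxy-3-icosyl-5-methoxycyclohexa-2,5-diene-1,4-dione | CCCCCCCCCCCCCCCCCCCCC1=C(O)C(=O)C=C(OC)C1=O | target

Total step count: 8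
Longest linear sequence: 8 steps (1 to 18)

Steps most likely to fail

Step 6. The second aryl migration may lag behind oxidation of the electron-rich mono-stage and of the tetrol by peroxide. That would degrade the ring and starve the second formyl group of oxidant. The soap-like sodium salt may also aggregate and slow the addition of hydroperoxide. The fallback sets out from 7 and comes back at 17. It makes the C1–O and C5–O bonds by copper-catalysed C–O coupling instead of by migration.
- Twofold bromination of 7 (NBS, 2.1 equiv, MeCN/CH2Cl2, 0 °C to rt) at the two activated positions should give 1,5-dibromo-3-icosyl-2,4-dimethoxybenzene F1.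
- Ullmann-type methoxylation (NaOMe, CuI, DMF/MeOH, 110 °C, Ar) should give 3-icosyl-1,2,4,5-tetramethoxybenzene F2.
- Oxidative demethylation with (NH4)2Ce(NO3)6 in MeCN/H2O at 0 °C should give 3-icosyl-2,5-dimethoxycyclohexa-2,5-diene-1,4-dione F3.
- Hydrolysis of both vinylogous esters (2 M NaOH, EtOH, reflux, then HCl) should deliver 17.

Step 5. Formylation may stall once the first formyl group has deactivated the ring. Aminomethylated or benzoxazine-type oligomers may resist hydrolysis, and the waxy substrate may dissolve poorly in CF3CO2H. The fallback sets out from 7 and comes back at 12. It reverses the order of ether cleavage and formylation and uses an oxocarbenium electrophile that needs no redox step.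
- Rieche formylation of 7 (Cl2CHOMe in excess, TiCl4, CH2Cl2, 0 °C to reflux, repeated on the mono-aldehyde if necessary) should give 5-icosyl-4,6-dimethoxybenzene-1,3-dicarbaldehyde F4.
- BCl3 in CH2Cl2 (−78 °C to rt, then water) should cleave both ethers with chelation assistance from the ortho formyl groups and give 12.

Step 8. Discrimination between the outer and the inner hydroxyl may be lost, with run-on to the dimethyl ether, or exchange may be sluggish because the compound dissolves poorly in methanol. The fallback sets out from 9 and comes back at 18. It settles the position of the methyl group by symmetry instead of by a rate difference.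
- Dibromination of 9 (Br2, 2 equiv, CH2Cl2/AcOH, 0 °C) should give 4,6-dibromo-2-icosylbenzene-1,3-diol F5.
- Copper-catalysed methoxylation of the ortho-bromophenoxide units (NaOMe in excess, CuI, DMF/MeOH, 110 °C, Ar) should give 2-icosyl-4,6-dimethoxybenzene-1,3-diol F6, in which both outer oxygens carry methyl and both inner ones are free.
- Oxidation of one 4-methoxyphenol unit with PhI(OAc)2 in MeCN/H2O at 0 °C removes one methyl group. Either para pair gives the same quinone, so 18 should result as a single isomer.

Further compounds
F1 | step 6 | 1,5-dibromo-3-icosyl-2,4-dimethoxybenzene | CCCCCCCCCCCCCCCCCCCCc1c(OC)c(Br)cc(Br)c1OC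
F2 | step 6 | 3-icosyl-1,2,4,5-tetramethoxybenzene | CCCCCCCCCCCCCCCCCCCCc1c(OC)c(OC)cc(OC)c1OC
F3 | step 6 | 3-icosyl-2,5-dimethoxycyclohexa-2,5-diene-1,4-dione | CCCCCCCCCCCCCCCCCCCCC1=C(OC)C(=O)C=C(OC)C1=O
F4 | step 5 | 5-icosyl-4,6-dimethoxybenzene-1,3-dicarbaldehyde | CCCCCCCCCCCCCCCCCCCCc1c(OC)c(C=O)cc(C=O)c1OC
F5 | step 8 | 4,6-dibromo-2-icosylbenzene-1,3-diol | CCCCCCCCCCCCCCCCCCCCc1c(O)c(Br)cc(Br)c1O
F6 | step 8 | 2-icosyl-4,6-dimethoxybenzene-1,3-diol | CCCCCCCCCCCCCCCCCCCCc1c(O)c(OC)cc(OC)c1O
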